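**Plan**

1. Ring numbering used below: C1 = CH carrying the side chain, C2 = C(CH3)–O, C3 = CH–O, C4 = C(CH3)=, C5 = =CH, C6 = C(CH3)(pyronyl). The retrosynthesis cuts the side-chain CH(OH)–CH(CH3) bond (aldol), the C(=CH2)–CHO bond (carbonylation of an enol triflate), the epoxide C3–O bond (trans-2,3-diol monosulfonate), then C2–C3 and C1–C6 together (Diels–Alder), then the O–Si–O tether and the bond between the pyrone ethyl carbon and the enal.
2. Enabling feature: C4=C5 is the only double bond of the carbocycle, and C2–C3 and C1–C6 are the ring bonds leaving its two allylic carbons. That is a Diels–Alder retron (diene C3=C4–C5=C6, dienophile C1=C2). C2 and C3 both carry oxygen, so the dienol oxygen of an enal and the enol oxygen of acetylacetone can be tied through one silicon atom.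
3. Forward order: pyranone ring (steps 1–3), enal, mixed bis-enol silane, then the cycloaddition, which closes the cyclohexene and a temporary dioxasilolane in one operation (step 6). Acetyl is then turned into a 2-substituted acrolein (steps 7, 8), the silylene is removed, the epoxide is closed with inversion at C3 (steps 9, 10), and the side chain is added by aldol (step 11).
4. Stereochemistry: the relative configuration of C1, C2, C3 and C6 comes from the alkene geometries and the acetyl-endo, tether-exo transition state of step 6. C3 is inverted in the epoxide closure. The two side-chain centres come from the chiral boron enolate. The absolute configuration of the ring is selected in step 11 by separation of diastereomers.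

Key step: step 6

Remark: 7 is treated as not commercial and is made in steps 1 to 3; the cycloaddition substrate is achiral, so 16 to 24 are racemates (SMILES show the enantiomer that ends in 28) and the reagent-controlled aldol of step 11 turns the two enantiomers of 24 into separable diastereomers; α is the ring face of the C1 side chain, β the other face, and Py = 6-methoxy-3,5-dimethyl-4-oxo-4H-pyran-2-yl.

**Route**

Step 1
Reactants: 1 methyl 2-methyl-3-oxopentanoate; 2 methyl propanoate
Product: 4 methyl 2,4-dimethyl-3,5-dioxoheptanoate, via sodium lithium dienolate 3 (not isolated)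
Conditions: NaH, THF, 0 °C; n-BuLi, 0 °C; 2 (0.5 equiv), 0 °C to rt; aq HCl
Reagents that add atoms: methyl propanoate CCC(=O)OC
Why: Claisen-type C-acylation of the β-keto ester dianion at its more nucleophilic γ-carbon; the stereocentres formed are lost in step 2.

Step 2
Reactants: 4 methyl 2,4-dimethyl-3,5-dioxoheptanoate
Product: 5 6-ethyl-4-hydroxy-3,5-dimethyl-2H-pyran-2-one
Conditions: DBU, toluene, reflux
Reagents that add atoms: none
Why: base-promoted lactonisation of the C5 enol onto the ester (intramolecular acyl substitution) should give the 4-hydroxy-2-pyranone, with no stereocentre left.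

Step 3
Reactants: 5 6-ethyl-4-hydroxy-3,5-dimethyl-2H-pyran-2-one; 6 methyl trifluoromethanesulfonate
Product: 7 6-ethyl-2-methoxy-3,5-dimethyl-4H-pyran-4-one
Conditions: MeOTf, CH2Cl2, rt; aq NaHCO3
Reagents that add atoms: methyl trifluoromethanesulfonate COS(=O)(=O)C(F)(F)F
Why: O-methylation of the lactone carbonyl oxygen by the hard alkylating agent, then loss of the 4-OH proton, should give the 2-methoxy-4-pyranone and not the 4-methoxy-2-pyranone.

Step 4
Reactants: 7 6-ethyl-2-methoxy-3,5-dimethyl-4H-pyran-4-one; 8 (E)-3-ethoxy-2-methylprop-2-enal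
Product: 11 (2E)-4-Py-2-methylpent-2-enal, via lithium dienolate 9 (not isolated), via aldol adduct 10 (not isolated)
Conditions: LiN(SiMe3)2, THF, −78 °C; 8; then 1 M HCl, THF, 0 °C to rt
Reagents that add atoms: (E)-3-ethoxy-2-methylprop-2-enal CCO/C=C(\C)C=O
Why: vinylogous aldol addition of the pyrone ethyl anion to the aldehyde, then acid-induced allylic transposition and hydrolysis of the β-hydroxy enol ether, should give the thermodynamically preferred (E)-enal; the new C4 stereocentre is removed in step 5.

Step 5
Reactants: 11 (2E)-4-Py-2-methylpent-2-enal; 12 di-tert-butylsilyl bis(trifluoromethanesulfonate); 13 pentane-2,4-dione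
Product: 15 mixed bis-enol silane, via dienyl silyl triflate 14 (not isolated)
Conditions: t-Bu2Si(OTf)2, Et3N, CH2Cl2, −78 to 0 °C; then 13, Et3N, 0 °C to rt; non-aqueous work-up (pentane, basic alumina)
Reagents that add atoms: di-tert-butylsilyl bis(trifluoromethanesulfonate) CC(C)(C)[Si](OS(=O)(=O)C(F)(F)F)(OS(=O)(=O)C(F)(F)F)C(C)(C)C; pentane-2,4-dione CC(=O)CC(C)=O
Why: soft γ-enolisation of the s-trans enal by the silyl triflate and amine should give the (1E,3E)-dienyl silyl ether (pyrone outside, to avoid allylic 1,3-strain), and the second, slower substitution at the hindered silicon by the acetylacetone enol gives the mixed silyl bis-enol ether (sequential O-silylation).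

Step 6
Reactants: 15 mixed bis-enol silane
Product: 16 trans-fused silylene adduct (racemic)
Conditions: toluene (high dilution), BHT, 120–130 °C, sealed base-washed tube
Reagents that add atoms: none
Why: Proposed new method: a concerted thermal [4+2] cycloaddition between the 1-siloxy diene and the (E)-β-siloxy enone held on one silicon atom is expected, with the s-cis diene favoured because its C4 methyl clashes with the inside methyl at the pyronyl terminus in the s-trans form; the closest known reaction type is the type 1 intramolecular Diels–Alder reaction of 1,3,8-nonatrienes and of silyl-acetal-tethered trienes, which has not been shown with two enol oxygens on silicon. The cyclohexene closes suprafacially on both components, and the 1,3-dioxa-2-silolane closes in the fused mode, because the O–Si–O tether joins the diene terminus C3 to the dienophile carbon C2 that bonds to it; this fixes the regiochemistry whatever the electronic preference. The (1E,3E) diene geometry puts the C3 oxygen and the pyrone on one face and the C3 hydrogen and the C6 methyl on the other, and the (E)-enone geometry puts acetyl cis to the C2 methyl. The acetyl-endo, tether-exo transition state then gives the trans-fused silylene with O2 and O3 anti and acetyl cis to the pyrone. The selectivity needed is endo over exo, that is trans- over cis-fusion; it should be secured by the secondary-orbital preference of the acetyl group and by the tert-butyl groups on silicon, one of which would be forced under the diene in the cis-fused transition state. The adduct is racemic because the substrate is achiral.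

Step 7
Reactants: 16 trans-fused silylene adduct; 17 N-phenylbis(trifluoromethanesulfonimide)
Product: 19 enol triflate, via potassium enolate 18 (not isolated)
Conditions: KN(SiMe3)2, THF, −78 °C; PhNTf2, −78 to 0 °C; aq NH4Cl
Reagents that add atoms: N-phenylbis(trifluoromethanesulfonimide) O=S(=O)(N(c1ccccc1)S(=O)(=O)C(F)(F)F)C(F)(F)F
Why: kinetic deprotonation at the acetyl methyl group (the C1–H is flanked by two fully substituted carbons) and O-triflation of the enolate should give the terminal enol triflate without touching a stereocentre.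

Step 8
Reactants: 19 enol triflate; 20 carbon monoxide
Product: 21 silylene-protected enal
Conditions: Pd(PPh3)4 (cat.), LiCl, CO (1 atm), Bu3SnH (slow addition), THF, 50 °C
Reagents that add atoms: carbon monoxide [C-]#[O+]
Why: oxidative addition of the alkenyl triflate to zerovalent palladium, CO insertion and hydride transfer from tin to the acylpalladium (reductive carbonylation) should give the 2-substituted acrolein and leave the silylene and the pyrone alone.

Step 9
Reactants: 21 silylene-protected enal
Product: 22 trans-diol enal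
Conditions: HF·pyridine, pyridine, THF, 0 °C
Reagents that add atoms: none
Why: fluoride-driven cleavage of the strained five-membered silylene (Si–F bond formation) under buffered conditions should free the tertiary C2–OH (β) and the secondary allylic C3–OH (α) without change at either carbon.

Step 10
Reactants: 22 trans-diol enal
Product: 24 epoxy enal, via allylic mesylate 23 (not isolated)
Conditions: Ms2O, Et3N, CH2Cl2, −20 °C; then DBU, 0 °C to rt
Reagents that add atoms: none
Why: the secondary C3–OH is sulfonylated in preference to the tertiary C2–OH, and the C2 alkoxide then displaces the mesylate from the β face (intramolecular SN2, trans-diaxial), which inverts C3 and puts the epoxide on the face opposite the side chain and the pyrone.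

Step 11
Reactants: 24 epoxy enal (racemic); 25 pentan-3-one
Product: 28 target CNP0233636.2, via boron enolate 26 (not isolated), via boron aldolate 27 (not isolated)
Conditions: (+)-Ipc2BOTf (Ipc = isopinocampheyl, from (−)-α-pinene), i-Pr2NEt, CH2Cl2, −78 °C; 24, −78 to −20 °C; MeOH, pH 7 buffer, H2O2, 0 °C; chromatographic removal of the diastereomer
Reagents that add atoms: pentan-3-one CCC(=O)CC
Why: chair-like (Zimmerman–Traxler) addition of the (Z)-diisopinocampheylboron enolate should give the syn aldol, with the (−)-α-pinene-derived ligands chosen to direct the enolate to the Re face of the aldehyde so that the carbinol and α-methyl centres are set by the reagent; the racemic enal therefore gives 28 together with the diastereomer from ent-24, which is separated.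

**Compound list**

1 | methyl 2-methyl-3-oxopentanoate (racemic) | CCC(=O)C(C)C(=O)OC | starting material
2 | methyl propanoate | CCC(=O)OC | starting material
3 | sodium lithium dienolate (2,4-dianion) of 1 | [Na+].[Li+].CC=C([O-])C(C)=C([O-])OC | intermediate
4 | methyl 2,4-dimethyl-3,5-dioxoheptanoate (stereoisomer and tautomer mixture) | CCC(=O)C(C)C(=O)C(C)C(=O)OC | intermediate
5 | 6-ethyl-4-hydroxy-3,5-dimethyl-2H-pyran-2-one | CCc1oc(=O)c(C)c(O)c1C | intermediate
6 | methyl trifluoromethanesulfonate | COS(=O)(=O)C(F)(F)F | starting material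
7 | 6-ethyl-2-methoxy-3,5-dimethyl-4H-pyran-4-one | CCc1oc(OC)c(C)c(=O)c1C | intermediate
8 | (E)-3-ethoxy-2-methylprop-2-enal | CCO/C=C(\C)C=O | starting material
9 | lithium dienolate of 7 (deprotonated at the ethyl CH2) | [Li+].CC=C1OC(OC)=C(C)C([O-])=C1C | intermediate
10 | 2-[(4E)-5-ethoxy-3-hydroxy-4-methylpent-4-en-2-yl]-6-methoxy-3,5-dimethyl-4H-pyran-4-one (diastereomer mixture) | CCO/C=C(\C)C(O)C(C)c1oc(OC)c(C)c(=O)c1C | intermediate
11 | (2E)-4-(6-methoxy-3,5-dimethyl-4-oxo-4H-pyran-2-yl)-2-methylpent-2-enal (racemic at C4) | O=C/C(C)=C/C(C)c1oc(OC)c(C)c(=O)c1C | intermediate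
12 | di-tert-butylsilyl bis(trifluoromethanesulfonate) | CC(C)(C)[Si](OS(=O)(=O)C(F)(F)F)(OS(=O)(=O)C(F)(F)F)C(C)(C)C | starting material
13 | pentane-2,4-dione | CC(=O)CC(C)=O | starting material
14 | di-tert-butyl{[(1E,3E)-2-methyl-4-Py-penta-1,3-dien-1-yl]oxy}silyl trifluoromethanesulfonate | CC(C)(C)[Si](OS(=O)(=O)C(F)(F)F)(C(C)(C)C)O/C=C(\C)/C=C(\C)c1oc(OC)c(C)c(=O)c1C | intermediate
15 | (3E)-4-[di-tert-butyl{[(1E,3E)-2-methyl-4-Py-penta-1,3-dien-1-yl]oxy}silyloxy]pent-3-en-2-one | CC(=O)/C=C(\C)O[Si](C(C)(C)C)(C(C)(C)C)O/C=C(\C)/C=C(\C)c1oc(OC)c(C)c(=O)c1C | intermediate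
16 | cycloadduct: cyclohex-4-ene with C1 acetyl (α), C2 methyl (α) and O (β), C3 O (α), C4 methyl, C6 methyl (β) and Py (α), O2 and O3 bridged as a trans-fused di-tert-butylsilylene; racemic | CC(=O)[C@H]1[C@]2(C)O[Si](C(C)(C)C)(C(C)(C)C)O[C@H]2C(C)=C[C@@]1(C)c1oc(OC)c(C)c(=O)c1C | intermediate
17 | N-phenylbis(trifluoromethanesulfonimide) | O=S(=O)(N(c1ccccc1)S(=O)(=O)C(F)(F)F)C(F)(F)F | starting material
18 | potassium enolate of 16 (at the acetyl methyl group) | [K+].C=C([O-])[C@H]1[C@]2(C)O[Si](C(C)(C)C)(C(C)(C)C)O[C@H]2C(C)=C[C@@]1(C)c1oc(OC)c(C)c(=O)c1C | intermediate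
19 | enol triflate of 16 (C1 substituent = 1-(trifluoromethanesulfonyloxy)ethenyl); ring configuration as 16 | C=C(OS(=O)(=O)C(F)(F)F)[C@H]1[C@]2(C)O[Si](C(C)(C)C)(C(C)(C)C)O[C@H]2C(C)=C[C@@]1(C)c1oc(OC)c(C)c(=O)c1C | intermediate
20 | carbon monoxide | [C-]#[O+] | starting material
21 | silylene-protected enal (C1 substituent = 3-oxoprop-1-en-2-yl); ring configuration as 16 | C=C(C=O)[C@H]1[C@]2(C)O[Si](C(C)(C)C)(C(C)(C)C)O[C@H]2C(C)=C[C@@]1(C)c1oc(OC)c(C)c(=O)c1C | intermediate
22 | trans-diol enal: C2–OH β (tertiary), C3–OH α (secondary), C1 acrolein unit α, C6 Py α; racemic | C=C(C=O)[C@H]1[C@](C)(O)[C@@H](O)C(C)=C[C@@]1(C)c1oc(OC)c(C)c(=O)c1C | intermediate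
23 | C3 methanesulfonate of 22 | C=C(C=O)[C@H]1[C@](C)(O)[C@@H](OS(C)(=O)=O)C(C)=C[C@@]1(C)c1oc(OC)c(C)c(=O)c1C | intermediate
24 | epoxy enal: 2,3-epoxide on the β face, C1 acrolein unit, C2 methyl and C6 Py on the α face; racemic | C=C(C=O)[C@H]1[C@]2(C)O[C@@H]2C(C)=C[C@@]1(C)c1oc(OC)c(C)c(=O)c1C | intermediate
25 | pentan-3-one | CCC(=O)CC | starting material
26 | (Z)-pent-2-en-3-yl bis(isopinocampheyl)borinate (Ipc from (−)-α-pinene) | C/C=C(\OB([C@H]1C[C@H]2C[C@@H]([C@@H]1C)C2(C)C)[C@H]1C[C@H]2C[C@@H]([C@@H]1C)C2(C)C)CC | intermediate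
27 | bis(isopinocampheyl)boron aldolate of 28 | C=C([C@H](OB([C@H]1C[C@H]2C[C@@H]([C@@H]1C)C2(C)C)[C@H]1C[C@H]2C[C@@H]([C@@H]1C)C2(C)C)[C@@H](C)C(=O)CC)[C@H]1[C@]2(C)O[C@@H]2C(C)=C[C@@]1(C)c1oc(OC)c(C)c(=O)c1C | intermediate
28 | CNP0233636.2: syn-β-hydroxy ketone side chain (carbinol R, α-methyl carbon R) on the epoxy cyclohexene of 24 | C=C([C@H](O)[C@@H](C)C(=O)CC)[C@H]1[C@]2(C)O[C@@H]2C(C)=C[C@@]1(C)c1oc(OC)c(C)c(=O)c1C | target

**Step count and risks**

Total step count: 11. Longest linear sequence: 11 steps (1 to 28).

Steps most likely to fail: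

Step 6. The cycloaddition may be outrun by [1,5]-hydrogen shift of the inside methyl of the diene, by hydrolysis or E/Z drift of the two enol ethers, or it may close through the cis-fused (acetyl-exo) transition state. The fallback uses known reactions only, sets out from 7 and comes back at 24. Aldol addition of the lithium dienolate of 7 to methacrolein should give 2-(3-hydroxy-4-methylpent-4-en-2-yl)-6-methoxy-3,5-dimethyl-4H-pyran-4-one F1. Dehydration with TsOH in toluene should give 2-methoxy-3,5-dimethyl-6-[(2E)-4-methylpenta-2,4-dien-2-yl]-4H-pyran-4-one F2. An intermolecular Diels–Alder reaction of F2 with pent-3-yn-2-one (toluene, heat, or EtAlCl2) forms the same two ring bonds, with the regiochemistry set by the methyl and pyronyl groups of the diene, and gives 2-(6-acetyl-1,3,5-trimethylcyclohexa-2,5-dien-1-yl)-6-methoxy-3,5-dimethyl-4H-pyran-4-one F3. KOt-Bu followed by kinetic protonation with AcOH moves the enone double bond to C2=C3 and should give 2-(6-acetyl-1,3,5-trimethylcyclohexa-2,4-dien-1-yl)-6-methoxy-3,5-dimethyl-4H-pyran-4-one F4, with the C1 hydrogen delivered anti to the pyrone. KN(SiMe3)2 and PhNTf2 give the enol triflate of F4 F5, and Pd(PPh3)4, CO and Bu3SnH give the dienyl enal F6. Dimethyldioxirane should epoxidise the less hindered C2=C3 bond from the face anti to the C1 and C6 substituents and so return to racemic 24.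

Step 5. Double substitution at silicon, loss of the (1E,3E) geometry during soft enolisation, and hydrolysis of the mixed bis-enol silane on handling are the likely failures. The fallback sets out from 14 (made from 11 as in step 5) and comes back at 15. The silyl triflate 14 is hydrolysed with wet pyridine to the isolable di-tert-butyl{[(1E,3E)-2-methyl-4-Py-penta-1,3-dien-1-yl]oxy}silanol F7, which can be purified. The enone arm is then built by PMe3- or DABCO-catalysed conjugate addition of the silanol O–H to pent-3-yn-2-one, which should give the (E)-β-siloxy enone of 15 directly.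

Step 11. Mismatched or poor facial selectivity with the chiral enal, opening of the vinyl epoxide by the boron Lewis acid, and a hard separation of the two diastereomers at the last stage are the likely failures; if the facial sense is opposite to the one assumed, the enantiomeric borane is used. The fallback changes the order of events, sets out from 21 and comes back at 28. The same boron aldol is run on the silylene-protected enal 21 and should give the silylene-protected aldol F8, with the diastereomer from ent-21 separated at this earlier stage. TESOTf and 2,6-lutidine give the triethylsilyl ether of F8 F9. HF·pyridine at low temperature removes the strained silylene but not the TES group and gives the TES-protected trans-diol F10. Ms2O and Et3N, then DBU, give the TES-protected epoxide F11, and buffered HF·pyridine removes the TES group to give 28.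

Further compounds
F1 | step 6 | 2-(3-hydroxy-4-methylpent-4-en-2-yl)-6-methoxy-3,5-dimethyl-4H-pyran-4-one | C=C(C)C(O)C(C)c1oc(OC)c(C)c(=O)c1C
F2 | step 6 | 2-methoxy-3,5-dimethyl-6-[(2E)-4-methylpenta-2,4-dien-2-yl]-4H-pyran-4-one | C=C(C)/C=C(\C)c1oc(OC)c(C)c(=O)c1C
F3 | step 6 | 2-(6-acetyl-1,3,5-trimethylcyclohexa-2,5-dien-1-yl)-6-methoxy-3,5-dimethyl-4H-pyran-4-one (racemic) | CC(=O)C1=C(C)CC(C)=C[C@@]1(C)c1oc(OC)c(C)c(=O)c1C
F4 | step 6 | 2-(6-acetyl-1,3,5-trimethylcyclohexa-2,4-dien-1-yl)-6-methoxy-3,5-dimethyl-4H-pyran-4-one, acetyl cis to pyronyl (racemic) | CC(=O)[C@H]1C(C)=CC(C)=C[C@@]1(C)c1oc(OC)c(C)c(=O)c1C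
F5 | step 6 | enol triflate of F4 | C=C(OS(=O)(=O)C(F)(F)F)[C@H]1C(C)=CC(C)=C[C@@]1(C)c1oc(OC)c(C)c(=O)c1C
F6 | step 6 | dienyl enal (3-oxoprop-1-en-2-yl in place of acetyl in F4) | C=C(C=O)[C@H]1C(C)=CC(C)=C[C@@]1(C)c1oc(OC)c(C)c(=O)c1C
F7 | step 5 | di-tert-butyl{[(1E,3E)-2-methyl-4-Py-penta-1,3-dien-1-yl]oxy}silanol | CC(C)(C)[Si](O)(C(C)(C)C)O/C=C(\C)/C=C(\C)c1oc(OC)c(C)c(=O)c1C
F8 | step 11 | silylene-protected aldol (side chain of 28 on the ring of 21) | C=C([C@H](O)[C@@H](C)C(=O)CC)[C@H]1[C@]2(C)O[Si](C(C)(C)C)(C(C)(C)C)O[C@H]2C(C)=C[C@@]1(C)c1oc(OC)c(C)c(=O)c1C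
F9 | step 11 | triethylsilyl ether of F8 | C=C([C@H](O[Si](CC)(CC)CC)[C@@H](C)C(=O)CC)[C@H]1[C@]2(C)O[Si](C(C)(C)C)(C(C)(C)C)O[C@H]2C(C)=C[C@@]1(C)c1oc(OC)c(C)c(=O)c1C
F10 | step 11 | TES-protected trans-diol | C=C([C@H](O[Si](CC)(CC)CC)[C@@H](C)C(=O)CC)[C@H]1[C@](C)(O)[C@@H](O)C(C)=C[C@@]1(C)c1oc(OC)c(C)c(=O)c1C
F11 | step 11 | TES-protected epoxide (triethylsilyl ether of 28) | C=C([C@H](O[Si](CC)(CC)CC)[C@@H](C)C(=O)CC)[C@H]1[C@]2(C)O[C@@H]2C(C)=C[C@@]1(C)c1oc(OC)c(C)c(=O)c1C
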